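**Retrosynthetic overview**

1. The target is a 5,7-dihydroxyisoflavone (rings A and C) whose ring B is fused to a (3R)-3-hydroxy-2,2-dimethyldihydropyran (ring D). The strategy rests on ring A: C8a lies ortho, and C5 and C7 lie ortho and para, to the C4 carbonyl. One symmetric 2,4,6-trifluorobenzoyl unit therefore supplies the leaving group for the O1–C8a closure and two activated C–F sites that become C–O afterwards.
2. Key disconnection: C3–C4 and O1–C8a of ring C, leading back to enamine 14 of the ring B/D arylacetaldehyde and 2,4,6-trifluorobenzoyl chloride 15.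
3. Enamine 14 comes from the C8-formyl chroman by one-carbon homologation; the R centre at C3 of ring D comes from asymmetric epoxidation of chromene 6 and hydride opening at the benzylic carbon.
4. Chromene 6 (ring D) comes from 2,4-dihydroxybenzaldehyde (ring B) by an aryl propargyl ether Claisen cascade.
5. Ring order: B (bought), D (step 3), then C with ring A delivered intact (step 11); fluoride-to-benzyloxy exchange and global hydrogenolysis finish the route.

Key step: step 11

Assumption: (R,R)-(salen)MnCl is taken to give the (3R,4R)-oxirane of a 2,2-dimethylchromene, as is the rule for this substrate class; if the opposite sense were found, the (S,S)-complex would be used.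

**Route**

Step 1
Reactants: 1 2,4-dihydroxybenzaldehyde
Product: 2 4-(benzyloxy)-2-hydroxybenzaldehyde
Conditions: BnBr (1.05 equiv), NaHCO3, KI (cat.), MeCN, reflux
Reagents that add atoms: benzyl bromide, BrCc1ccccc1
Why: Williamson etherification in which the weak base ionises only the free 4-OH, the 2-OH being held in a hydrogen bond to the formyl oxygen, so the 4-ether should form selectively.

Step 2
Reactants: 2 4-(benzyloxy)-2-hydroxybenzaldehyde; 3 3-chloro-3-methylbut-1-yne
Product: 4 4-(benzyloxy)-2-[(2-methylbut-3-yn-2-yl)oxy]benzaldehyde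
Conditions: DBU, CuCl2·2H2O (cat.), MeCN, 0 °C → rt
Reagents that add atoms: none
Why: Copper-catalysed propargylic etherification of a phenoxide with a tertiary propargylic chloride is the standard entry to aryl 1,1-dimethylpropargyl ethers, and DBU fully ionises the hydrogen-bonded 2-OH.

Step 3
Reactants: 4 4-(benzyloxy)-2-[(2-methylbut-3-yn-2-yl)oxy]benzaldehyde
Product: 6 5-(benzyloxy)-2,2-dimethyl-2H-chromene-8-carbaldehyde, via ortho-allenylphenol 5 (not isolated)
Conditions: 1,2-dichlorobenzene, 180 °C
Reagents that add atoms: none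
Why: The aromatic propargyl Claisen rearrangement can only reach C3 because C1 carries the formyl group, and allenylphenol 5 should close to the 2,2-dimethylchromene by [1,5]-hydrogen shift and oxa-6π electrocyclisation, which forms ring D.

Step 4
Reactants: 6 5-(benzyloxy)-2,2-dimethyl-2H-chromene-8-carbaldehyde
Product: 7 (3R,4R)-5-(benzyloxy)-3,4-epoxy-2,2-dimethylchromane-8-carbaldehyde
Conditions: (R,R)-(salen)MnCl (Jacobsen catalyst, C36H52ClMnN2O2, 5 mol %), 4-phenylpyridine N-oxide, aq. NaOCl (pH 11.3), CH2Cl2, 0 °C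
Reagents that add atoms: sodium hypochlorite, [Na+].[O-]Cl
Why: Jacobsen–Katsuki epoxidation, for which cis-olefinic 2,2-dimethylchromenes are the best substrate class; the (R,R)-salen ligand steers oxygen transfer to one face of C3=C4 and so sets C3 as R, while the formyl group para to the benzyloxy group tempers the acid lability of the benzylic oxirane.

Step 5
Reactants: 7 (3R,4R)-5-(benzyloxy)-3,4-epoxy-2,2-dimethylchromane-8-carbaldehyde
Product: 8 (3R)-5-(benzyloxy)-8-(hydroxymethyl)-2,2-dimethylchroman-3-ol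
Conditions: LiAlH4, THF, 0 °C → rt; Fieser work-up
Reagents that add atoms: none
Why: Hydride opens the oxirane by SN2 attack at the benzylic C4 (C3 is shielded by the quaternary C2), so the C3–O bond and its R configuration are kept, and the aldehyde is reduced in the same operation.

Step 6
Reactants: 8 (3R)-5-(benzyloxy)-8-(hydroxymethyl)-2,2-dimethylchroman-3-ol
Product: 9 (3R)-5-(benzyloxy)-3-hydroxy-2,2-dimethylchromane-8-carbaldehyde
Conditions: activated MnO2 (excess), CH2Cl2, rt
Reagents that add atoms: none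
Why: MnO2 oxidation is selective for the benzylic primary alcohol and should leave the unactivated secondary alcohol at C3 untouched.

Step 7
Reactants: 9 (3R)-5-(benzyloxy)-3-hydroxy-2,2-dimethylchromane-8-carbaldehyde
Product: 10 (3R)-5-(benzyloxy)-8-(2-methoxyethenyl)-2,2-dimethylchroman-3-ol (E/Z mixture)
Conditions: Ph3P(CH2OMe)Cl (3 equiv), KOtBu (3 equiv), THF, 0 °C → rt
Reagents that add atoms: (methoxymethyl)triphenylphosphonium chloride, COC[P+](c1ccccc1)(c1ccccc1)c1ccccc1.[Cl-]
Why: Wittig methoxymethylenation of a non-enolisable aryl aldehyde, with excess ylide to cover the free hydroxyl, which as its alkoxide is a spectator.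

Step 8
Reactants: 10 (3R)-5-(benzyloxy)-8-(2-methoxyethenyl)-2,2-dimethylchroman-3-ol
Product: 11 (3R)-3,5-bis(benzyloxy)-8-(2-methoxyethenyl)-2,2-dimethylchromane (E/Z mixture)
Conditions: NaH, BnBr, Bu4NI (cat.), DMF, 0 °C → rt
Reagents that add atoms: benzyl bromide, BrCc1ccccc1
Why: Williamson benzylation of the secondary alkoxide, placed at the enol ether stage because that group is inert to strong base whereas an aldehyde would not be.

Step 9
Reactants: 11 (3R)-3,5-bis(benzyloxy)-8-(2-methoxyethenyl)-2,2-dimethylchromane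
Product: 12 2-[(3R)-3,5-bis(benzyloxy)-2,2-dimethylchroman-8-yl]acetaldehyde
Conditions: 2 M aq. HCl, THF, 45 °C; crude product used at once
Reagents that add atoms: water, O
Why: Acid hydrolysis of the enol ether (C-protonation, hydration of the oxocarbenium ion, loss of methanol) gives the arylacetaldehyde under conditions that both benzyl ethers tolerate.

Step 10
Reactants: 12 2-[(3R)-3,5-bis(benzyloxy)-2,2-dimethylchroman-8-yl]acetaldehyde; 13 pyrrolidine
Product: 14 1-{(E)-2-[(3R)-3,5-bis(benzyloxy)-2,2-dimethylchroman-8-yl]ethenyl}pyrrolidine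
Conditions: pyrrolidine (1.5 equiv), 4 Å molecular sieves, toluene, 0 °C → rt; volatiles removed in vacuo
Reagents that add atoms: none
Why: Enamine condensation of an aldehyde with a secondary amine, in which conjugation with the arene should favour the E-configured β-aminostyrene.

Step 11
Reactants: 14 1-{(E)-2-[(3R)-3,5-bis(benzyloxy)-2,2-dimethylchroman-8-yl]ethenyl}pyrrolidine; 15 2,4,6-trifluorobenzoyl chloride
Product: 18 3-[(3R)-3,5-bis(benzyloxy)-2,2-dimethylchroman-8-yl]-5,7-difluoro-4H-chromen-4-one, via pyrrolidinyl enaminone 16 (not isolated), via hydroxymethylene ketone 17 (not isolated)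
Conditions: Et3N, toluene, 0 °C → rt; then 1 M aq. HCl, THF, rt; organic phase dried, solvent switched without isolation; then K2CO3, DMF, 60 °C
Reagents that add atoms: water, O
Why: The enamine carbon that bears the aryl group (β to nitrogen) attacks acid chloride 15 to form C3–C4, and loss of HCl to Et3N gives vinylogous amide 16, whose amino group is exchanged for hydroxyl by dilute aqueous acid to give 17, so that the future O1 comes from water. With K2CO3 the enolate oxygen of 17 adds to one ortho C–F carbon of the trifluorophenyl ketone; the Meisenheimer anion is delocalised into the C4 carbonyl and collapses with loss of fluoride to form O1–C8a. The closest known reaction type is the Grohe–Heitzer sequence, acylation of an enamine by a polyfluorobenzoyl chloride followed by intramolecular SNAr, which is established for quinolones and chromones. Ring C closes as a six-membered ring by intramolecular addition–elimination at an aromatic carbon (formally 6-endo-trig with respect to the C4a=C8a bond). No stereocentre is formed, and the R centre of ring D is remote from all reacting sites and cannot epimerise. The step needs C- over N-acylation, which is inherent to enamines because N-acylation is reversible, and intramolecular over intermolecular fluoride displacement, which the six-membered transition state secures; the two ortho fluorines are equivalent by symmetry, so only one chromone can form, and the C5 and C7 fluorines are kept for step 12.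

Step 12
Reactants: 18 3-[(3R)-3,5-bis(benzyloxy)-2,2-dimethylchroman-8-yl]-5,7-difluoro-4H-chromen-4-one
Product: 19 5,7-bis(benzyloxy)-3-[(3R)-3,5-bis(benzyloxy)-2,2-dimethylchroman-8-yl]-4H-chromen-4-one
Conditions: BnOH (2.5 equiv), NaH (2.4 equiv), THF/DMF, 0 → 50 °C; dilute aq. HCl work-up
Reagents that add atoms: benzyl alcohol, OCc1ccccc1
Why: Twofold SNAr in which benzyloxide displaces the fluorides para (C7) and ortho (C5) to the C4 carbonyl through carbonyl-stabilised Meisenheimer complexes, while addition of the alkoxide at C2 is reversible without water and the acidic work-up should re-close any opened pyranone.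

Step 13
Reactants: 19 5,7-bis(benzyloxy)-3-[(3R)-3,5-bis(benzyloxy)-2,2-dimethylchroman-8-yl]-4H-chromen-4-one
Product: 20 5,7-dihydroxy-3-[(3R)-3,5-dihydroxy-2,2-dimethyl-3,4-dihydro-2H-chromen-8-yl]-4H-chromen-4-one
Conditions: H2 (1 atm), Pd/C, EtOAc/MeOH, rt; stopped when four equivalents of H2 are taken up
Reagents that add atoms: none
Why: Catalytic hydrogenolysis cleaves the three aryl and one alkyl benzyl ethers at the O–CH2Ph bond, so the C3–O bond and its R configuration are untouched, and it should be faster than reduction of the vinylogous ester C2=C3 of ring C.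

**Compound list**

1 | 2,4-dihydroxybenzaldehyde | O=Cc1ccc(O)cc1O | starting material
2 | 4-(benzyloxy)-2-hydroxybenzaldehyde | O=Cc1ccc(OCc2ccccc2)cc1O | intermediate
3 | 3-chloro-3-methylbut-1-yne | CC(C)(Cl)C#C | starting material
4 | 4-(benzyloxy)-2-[(2-methylbut-3-yn-2-yl)oxy]benzaldehyde | O=Cc1ccc(OCc2ccccc2)cc1OC(C)(C)C#C | intermediate
5 | 4-(benzyloxy)-2-hydroxy-3-(3-methylbuta-1,2-dien-1-yl)benzaldehyde (ortho-allenylphenol, not isolated) | O=Cc1ccc(OCc2ccccc2)c(C=C=C(C)C)c1O | intermediate
6 | 5-(benzyloxy)-2,2-dimethyl-2H-chromene-8-carbaldehyde | CC1(C)C=Cc2c(OCc3ccccc3)ccc(C=O)c2O1 | intermediate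
7 | (3R,4R)-5-(benzyloxy)-3,4-epoxy-2,2-dimethylchromane-8-carbaldehyde (cis-fused oxirane across C3–C4) | CC1(C)Oc2c(C=O)ccc(OCc3ccccc3)c2[C@H]2O[C@@H]12 | intermediate
8 | (3R)-5-(benzyloxy)-8-(hydroxymethyl)-2,2-dimethylchroman-3-ol | CC1(C)Oc2c(CO)ccc(OCc3ccccc3)c2C[C@H]1O | intermediate
9 | (3R)-5-(benzyloxy)-3-hydroxy-2,2-dimethylchromane-8-carbaldehyde | CC1(C)Oc2c(C=O)ccc(OCc3ccccc3)c2C[C@H]1O | intermediate
10 | (3R)-5-(benzyloxy)-8-(2-methoxyethenyl)-2,2-dimethylchroman-3-ol (E/Z mixture) | CC1(C)Oc2c(C=COC)ccc(OCc3ccccc3)c2C[C@H]1O | intermediate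
11 | (3R)-3,5-bis(benzyloxy)-8-(2-methoxyethenyl)-2,2-dimethylchromane (E/Z mixture) | CC1(C)Oc2c(C=COC)ccc(OCc3ccccc3)c2C[C@H]1OCc1ccccc1 | intermediate
12 | 2-[(3R)-3,5-bis(benzyloxy)-2,2-dimethylchroman-8-yl]acetaldehyde | CC1(C)Oc2c(CC=O)ccc(OCc3ccccc3)c2C[C@H]1OCc1ccccc1 | intermediate
13 | pyrrolidine | C1CCNC1 | starting material
14 | 1-{(E)-2-[(3R)-3,5-bis(benzyloxy)-2,2-dimethylchroman-8-yl]ethenyl}pyrrolidine | CC1(C)Oc2c(/C=C/N3CCCC3)ccc(OCc3ccccc3)c2C[C@H]1OCc1ccccc1 | intermediate
15 | 2,4,6-trifluorobenzoyl chloride | O=C(Cl)c1c(F)cc(F)cc1F | starting material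
16 | 2-[(3R)-3,5-bis(benzyloxy)-2,2-dimethylchroman-8-yl]-3-(pyrrolidin-1-yl)-1-(2,4,6-trifluorophenyl)prop-2-en-1-one (alkene geometry not defined, not isolated) | CC1(C)Oc2c(C(=CN3CCCC3)C(=O)c3c(F)cc(F)cc3F)ccc(OCc3ccccc3)c2C[C@H]1OCc1ccccc1 | intermediate
17 | 2-[(3R)-3,5-bis(benzyloxy)-2,2-dimethylchroman-8-yl]-3-hydroxy-1-(2,4,6-trifluorophenyl)prop-2-en-1-one (enol of the formyl ketone, not isolated) | CC1(C)Oc2c(C(=CO)C(=O)c3c(F)cc(F)cc3F)ccc(OCc3ccccc3)c2C[C@H]1OCc1ccccc1 | intermediate
18 | 3-[(3R)-3,5-bis(benzyloxy)-2,2-dimethylchroman-8-yl]-5,7-difluoro-4H-chromen-4-one | CC1(C)Oc2c(-c3coc4cc(F)cc(F)c4c3=O)ccc(OCc3ccccc3)c2C[C@H]1OCc1ccccc1 | intermediate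
19 | 5,7-bis(benzyloxy)-3-[(3R)-3,5-bis(benzyloxy)-2,2-dimethylchroman-8-yl]-4H-chromen-4-one | CC1(C)Oc2c(-c3coc4cc(OCc5ccccc5)cc(OCc5ccccc5)c4c3=O)ccc(OCc3ccccc3)c2C[C@H]1OCc1ccccc1 | intermediate
20 | 5,7-dihydroxy-3-[(3R)-3,5-dihydroxy-2,2-dimethyl-3,4-dihydro-2H-chromen-8-yl]-4H-chromen-4-one | CC1(C)Oc2c(-c3coc4cc(O)cc(O)c4c3=O)ccc(O)c2C[C@H]1O | target

**Step count**

Total steps: 13. Longest linear sequence: 13 steps, from 1 to 20.

**Steps most likely to fail**

Step 11 (key step). C-acylation of the hindered, electron-rich enamine may be slow, so that the enamine is hydrolysed back to the aldehyde, or the hydroxymethylene ketone may lose its formyl carbon by retro-Claisen cleavage during the basic closure. The fallback sets out from aldehyde 12, makes the C3–C4 bond by carbonyl addition and adds C2 last. 1-Bromo-2,4,6-trifluorobenzene is converted with i-PrMgCl·LiCl (THF, −20 °C) into 2,4,6-trifluorophenylmagnesium chloride F1, which is added to 12 at −40 °C to give 2-[(3R)-3,5-bis(benzyloxy)-2,2-dimethylchroman-8-yl]-1-(2,4,6-trifluorophenyl)ethanol F2 as a mixture of carbinol epimers, which is of no consequence. Dess–Martin oxidation should give the deoxybenzoin 2-[(3R)-3,5-bis(benzyloxy)-2,2-dimethylchroman-8-yl]-1-(2,4,6-trifluorophenyl)ethanone F3. Condensation with N,N-dimethylformamide dimethyl acetal (toluene, 90 °C) should give 2-[(3R)-3,5-bis(benzyloxy)-2,2-dimethylchroman-8-yl]-3-(dimethylamino)-1-(2,4,6-trifluorophenyl)prop-2-en-1-one F4. Dilute aqueous HCl then gives 17, and K2CO3 in DMF closes it to 18, where the route is rejoined. Any deformylated material from the main step would be F3 and could be recycled the same way.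

Step 12. Conjugate addition of benzyloxide at C2 may open the pyranone, and the second displacement may stall once the first benzyloxy group has made ring A more electron-rich. The fallback sets out from aldehyde 12 and brings in ring A already oxygenated by the classical deoxybenzoin route. Pinnick oxidation (NaClO2, NaH2PO4, 2-methylbut-2-ene, t-BuOH/H2O) gives [(3R)-3,5-bis(benzyloxy)-2,2-dimethylchroman-8-yl]acetic acid F5. Friedel–Crafts acylation of commercial 1,3,5-tris(benzyloxy)benzene through the mixed trifluoroacetic anhydride (TFAA, CH2Cl2, 0 °C → rt) gives 2-[(3R)-3,5-bis(benzyloxy)-2,2-dimethylchroman-8-yl]-1-[2,4,6-tris(benzyloxy)phenyl]ethanone F6. MgBr2·OEt2 (toluene/Et2O, 70 °C) removes, by chelation, one of the two equivalent benzyl groups ortho to the carbonyl to give 1-[2,4-bis(benzyloxy)-6-hydroxyphenyl]-2-[(3R)-3,5-bis(benzyloxy)-2,2-dimethylchroman-8-yl]ethanone F7. N,N-Dimethylformamide dimethyl acetal (toluene, 90 °C) then adds C2 and closes ring C, and the route is rejoined at 19.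

Step 4. The formyl group may be oxidised by hypochlorite or by the oxo-manganese species in competition with oxygen transfer to the alkene, and the benzylic oxirane may open during work-up. The fallback sets out from 6 and masks the aldehyde instead of carrying it through a reduction and reoxidation. Ethylene glycol, PPTS and toluene under Dean–Stark conditions give 2-[5-(benzyloxy)-2,2-dimethyl-2H-chromen-8-yl]-1,3-dioxolane F8. The same epoxidation with (R,R)-(salen)MnCl and NaOCl gives 2-[(3R,4R)-5-(benzyloxy)-3,4-epoxy-2,2-dimethylchroman-8-yl]-1,3-dioxolane F9, which is reduced crude with LiAlH4 to (3R)-5-(benzyloxy)-8-(1,3-dioxolan-2-yl)-2,2-dimethylchroman-3-ol F10. Dilute HCl in THF/H2O releases the aldehyde, and the route is rejoined at 9, which also makes the MnO2 step unnecessary.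

**Further compounds**

F1 | step 11 | 2,4,6-trifluorophenylmagnesium chloride | Fc1cc(F)c([Mg]Cl)c(F)c1
F2 | step 11 | 2-[(3R)-3,5-bis(benzyloxy)-2,2-dimethylchroman-8-yl]-1-(2,4,6-trifluorophenyl)ethanol (carbinol epimers) | CC1(C)Oc2c(CC(O)c3c(F)cc(F)cc3F)ccc(OCc3ccccc3)c2C[C@H]1OCc1ccccc1
F3 | step 11 | 2-[(3R)-3,5-bis(benzyloxy)-2,2-dimethylchroman-8-yl]-1-(2,4,6-trifluorophenyl)ethanone | CC1(C)Oc2c(CC(=O)c3c(F)cc(F)cc3F)ccc(OCc3ccccc3)c2C[C@H]1OCc1ccccc1
F4 | step 11 | 2-[(3R)-3,5-bis(benzyloxy)-2,2-dimethylchroman-8-yl]-3-(dimethylamino)-1-(2,4,6-trifluorophenyl)prop-2-en-1-one | CC1(C)Oc2c(C(=CN(C)C)C(=O)c3c(F)cc(F)cc3F)ccc(OCc3ccccc3)c2C[C@H]1OCc1ccccc1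
F5 | step 12 | [(3R)-3,5-bis(benzyloxy)-2,2-dimethylchroman-8-yl]acetic acid | CC1(C)Oc2c(CC(=O)O)ccc(OCc3ccccc3)c2C[C@H]1OCc1ccccc1
F6 | step 12 | 2-[(3R)-3,5-bis(benzyloxy)-2,2-dimethylchroman-8-yl]-1-[2,4,6-tris(benzyloxy)phenyl]ethanone | CC1(C)Oc2c(CC(=O)c3c(OCc4ccccc4)cc(OCc4ccccc4)cc3OCc3ccccc3)ccc(OCc3ccccc3)c2C[C@H]1OCc1ccccc1
F7 | step 12 | 1-[2,4-bis(benzyloxy)-6-hydroxyphenyl]-2-[(3R)-3,5-bis(benzyloxy)-2,2-dimethylchroman-8-yl]ethanone | CC1(C)Oc2c(CC(=O)c3c(O)cc(OCc4ccccc4)cc3OCc3ccccc3)ccc(OCc3ccccc3)c2C[C@H]1OCc1ccccc1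
F8 | step 4 | 2-[5-(benzyloxy)-2,2-dimethyl-2H-chromen-8-yl]-1,3-dioxolane | CC1(C)C=Cc2c(OCc3ccccc3)ccc(C3OCCO3)c2O1
F9 | step 4 | 2-[(3R,4R)-5-(benzyloxy)-3,4-epoxy-2,2-dimethylchroman-8-yl]-1,3-dioxolane | CC1(C)Oc2c(C3OCCO3)ccc(OCc3ccccc3)c2[C@H]2O[C@@H]12
F10 | step 4 | (3R)-5-(benzyloxy)-8-(1,3-dioxolan-2-yl)-2,2-dimethylchroman-3-ol | CC1(C)Oc2c(C3OCCO3)ccc(OCc3ccccc3)c2C[C@H]1O
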